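**Retrosynthetic overview**

- Target 10 is a trans-(2S,3S)-2-aryl-3-methyl-2,3-dihydrobenzofuran (benzofuran numbering). Ring A is the 3-hydroxy-4,5-dimethoxyphenyl group on C2, ring B the dihydrofuran (O1, C2, C3, C3a, C7a), and ring C the benzo ring with 7-OMe and the 5-[(1R,2S)-1,2-dihydroxypropyl] chain.
- Late disconnections: the ring A silyl ether (fluoride), and the anti-diol, which goes back to a 1-aryl-1,2-propanedione (asymmetric transfer hydrogenation sets both carbinol centres).
- Key disconnection: ring B is opened at O1–C2 and C3a–C3 in one operation, giving an o-iodophenol (ring C, dione in place) and an E-propenylarene (ring A). The forward reaction is an enantioselective palladium-catalysed oxyarylation, a formal [3+2] heteroannulation.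
- Enabling feature: O1 and C3a are ortho neighbours on ring C (a phenol oxygen next to a C–I carbon), and C2–C3 is a former E-alkene whose C2 is benzylic to the para-methoxy-bearing ring A. This fixes the regiochemistry (aryl to C3, oxygen to C2) and the trans outcome; the dione para to O1 activates the iodophenol and is reduced afterwards.
- Ring order: rings A and C are bought as arenes; ring B is the only ring formed (step 5). Two branches of two steps each converge, then two more steps.

Key step: step 5

Assumption: the sense of asymmetric induction of the pyridine–oxazoline ligand in step 5 cannot be assigned with certainty in advance; the ligand enantiomer that gives (2S,3S)-7 would be chosen from the sense that the first run shows.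

**Route**

Step 1
Reactants: 1 3-hydroxy-4,5-dimethoxybenzaldehyde
Product: 2 3,4-dimethoxy-5-(triisopropylsilyloxy)benzaldehyde
Conditions: i-Pr3SiCl, imidazole, DMF, rt
Reagents that add atoms: triisopropylsilyl chloride, CC(C)[Si](Cl)(C(C)C)C(C)C
Why: Imidazole-promoted silyl ether formation at the only hydroxyl masks the ring A phenol against silver- and palladium-mediated oxidation in step 5; no stereocentre is involved.

Step 2
Reactants: 2 3,4-dimethoxy-5-(triisopropylsilyloxy)benzaldehyde
Product: 3 (E)-1,2-dimethoxy-5-(prop-1-en-1-yl)-3-(triisopropylsilyloxy)benzene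
Conditions: 5-(ethylsulfonyl)-1-phenyl-1H-tetrazole, KN(SiMe3)2 added to the mixture of both, DME, −60 °C to rt
Reagents that add atoms: 5-(ethylsulfonyl)-1-phenyl-1H-tetrazole, CCS(=O)(=O)c1nnnn1-c1ccccc1
Why: Julia–Kocienski olefination (carbanion addition, Smiles rearrangement, loss of SO2 and tetrazololate) should give the conjugated E-propenylarene selectively; the E geometry is what later becomes the trans C2/C3 relationship.

Step 3
Reactants: 4 1-(4-hydroxy-3-methoxyphenyl)propan-1-one
Product: 5 1-(4-hydroxy-3-iodo-5-methoxyphenyl)propan-1-one
Conditions: N-iodosuccinimide, cat. TsOH·H2O, MeCN, 0 °C to rt, dark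
Reagents that add atoms: N-iodosuccinimide, O=C1CCC(=O)N1I
Why: Electrophilic aromatic iodination should go to the only free position ortho to the phenol, since the other ortho carbon carries OMe, the para carbon carries the acyl group, and the two carbons ortho to the ketone are deactivated.

Step 4
Reactants: 5 1-(4-hydroxy-3-iodo-5-methoxyphenyl)propan-1-one
Product: 6 1-(4-hydroxy-3-iodo-5-methoxyphenyl)propane-1,2-dione
Conditions: SeO2, 1,4-dioxane/H2O, 95 °C
Reagents that add atoms: selenium dioxide, O=[Se]=O
Why: Riley oxidation converts the enolisable α-methylene of the aryl ethyl ketone into the 1,2-dione, and the acyl-deactivated iodophenol ring and the terminal methyl should be left alone.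

Step 5
Reactants: 6 1-(4-hydroxy-3-iodo-5-methoxyphenyl)propane-1,2-dione; 3 (E)-1,2-dimethoxy-5-(prop-1-en-1-yl)-3-(triisopropylsilyloxy)benzene
Product: 7 1-[(2S,3S)-2-(3,4-dimethoxy-5-(triisopropylsilyloxy)phenyl)-7-methoxy-3-methyl-2,3-dihydro-1-benzofuran-5-yl]propane-1,2-dione
Conditions: 3 (1.5 equiv), Pd2(dba)3 (2.5 mol%), 4-tert-butyl-2-(pyridin-2-yl)-4,5-dihydrooxazole (6 mol%) of the handedness that delivers (2S,3S)-7, Ag2CO3 (1.2 equiv), 1,4-dioxane, 45 °C, dark
Reagents that add atoms: none
Why: Proposed new method: oxidative addition of the C–I bond of 6 to zerovalent palladium and iodide abstraction by Ag2CO3 should give a cationic aryl–palladium complex of the pyridine–oxazoline ligand, which inserts the E-alkene of 3 in a syn fashion with the aryl going to the methyl-bearing carbon (future C3) and palladium to the benzylic carbon (future C2), after which the neighbouring phenoxide O1 forms the C2–O1 bond and zerovalent palladium is released. The closest known reaction types are the racemic palladium/Ag2CO3 oxyarylation (Heck-type heteroannulation) of E-propenylarenes and 2H-chromenes with o-iodophenols or o-hydroxyarenediazonium salts, which gives trans-2-aryl-3-methyl-2,3-dihydrobenzofurans, and the enantioselective Heck–Matsuda and redox-relay Heck arylations of acyclic 1,2-disubstituted alkenes with pyridine–oxazoline ligands; new is their combination, a ligand-controlled enantioselective oxyarylation of an acyclic propenylarene. Ring B is closed at C2–O1 by C–O bond formation on the palladium-bearing face from a six-membered oxapalladacycle (equivalent to a 5-exo closure of O1 onto the η3-benzyl carbon), the C3a–C3 bond having been made intermolecularly in the insertion. C3 is set by the ligand, which selects the alkene face in the irreversible migratory insertion; C2 follows from C3, because syn insertion into the E-alkene and closure with retention carry the E geometry into the trans ring, and even if C2 ionises (para-methoxy-stabilised benzylic cation) the ring should close anti to the C3 methyl. The step needs regioselectivity (aryl to C3, secured by η3-benzyl stabilisation of palladium next to electron-rich ring A), chemoselectivity over β-hydride elimination to the stilbene (secured by the chelating ortho-phenoxide, which holds palladium syn to the aryl on C3 so that C3–H cannot become syn-coplanar), and a phenol that survives silver (secured by the dione para to O1, which makes 6 electron-poor for oxidative addition and resistant to quinone methide formation).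

Step 6
Reactants: 7 1-[(2S,3S)-2-(3,4-dimethoxy-5-(triisopropylsilyloxy)phenyl)-7-methoxy-3-methyl-2,3-dihydro-1-benzofuran-5-yl]propane-1,2-dione
Product: 9 (1R,2S)-1-[(2S,3S)-2-(3,4-dimethoxy-5-(triisopropylsilyloxy)phenyl)-7-methoxy-3-methyl-2,3-dihydro-1-benzofuran-5-yl]propane-1,2-diol, via hydroxy ketone 8 (not isolated)
Conditions: RuCl[(S,S)-TsDPEN](p-cymene) (2 mol%), HCO2H/Et3N (5:2), EtOAc, 40 °C
Reagents that add atoms: none
Why: Noyori-type asymmetric transfer hydrogenation of a 1-aryl-1,2-propanedione should reduce the acetyl carbonyl first to the (S)-hydroxy ketone 8 and then the aryl ketone to the (1R)-carbinol with the same catalyst sense, with base-mediated epimerisation of 8 (dynamic kinetic resolution) funnelling material to the anti (1R,2S)-diol; both new centres are catalyst-controlled and remote from C2/C3, and the aryl silyl ether and ring B should be inert to the buffer.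

Step 7
Reactants: 9 (1R,2S)-1-[(2S,3S)-2-(3,4-dimethoxy-5-(triisopropylsilyloxy)phenyl)-7-methoxy-3-methyl-2,3-dihydro-1-benzofuran-5-yl]propane-1,2-diol
Product: 10 (1R,2S)-1-[(2S,3S)-2-(3-hydroxy-4,5-dimethoxyphenyl)-7-methoxy-3-methyl-2,3-dihydro-1-benzofuran-5-yl]propane-1,2-diol
Conditions: Bu4NF, AcOH, THF, 0 °C
Reagents that add atoms: none
Why: Fluoride cleavage of the aryl silyl ether under acetic acid buffering should free the ring A phenol without touching the diol, the benzylic ether of ring B or any of the four stereocentres.

**Compound list**

1 | 3-hydroxy-4,5-dimethoxybenzaldehyde | COc1cc(C=O)cc(O)c1OC | starting material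
2 | 3,4-dimethoxy-5-(triisopropylsilyloxy)benzaldehyde | COc1cc(C=O)cc(O[Si](C(C)C)(C(C)C)C(C)C)c1OC | intermediate
3 | (E)-1,2-dimethoxy-5-(prop-1-en-1-yl)-3-(triisopropylsilyloxy)benzene | COc1cc(/C=C/C)cc(O[Si](C(C)C)(C(C)C)C(C)C)c1OC | intermediate
4 | 1-(4-hydroxy-3-methoxyphenyl)propan-1-one | CCC(=O)c1ccc(O)c(OC)c1 | starting material
5 | 1-(4-hydroxy-3-iodo-5-methoxyphenyl)propan-1-one | CCC(=O)c1cc(I)c(O)c(OC)c1 | intermediate
6 | 1-(4-hydroxy-3-iodo-5-methoxyphenyl)propane-1,2-dione | CC(=O)C(=O)c1cc(I)c(O)c(OC)c1 | intermediate
7 | 1-[(2S,3S)-2-(3,4-dimethoxy-5-(triisopropylsilyloxy)phenyl)-7-methoxy-3-methyl-2,3-dihydro-1-benzofuran-5-yl]propane-1,2-dione | COc1cc([C@H]2Oc3c(OC)cc(C(=O)C(C)=O)cc3[C@@H]2C)cc(O[Si](C(C)C)(C(C)C)C(C)C)c1OC | intermediate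
8 | (2S)-1-[(2S,3S)-2-(3,4-dimethoxy-5-(triisopropylsilyloxy)phenyl)-7-methoxy-3-methyl-2,3-dihydro-1-benzofuran-5-yl]-2-hydroxypropan-1-one | COc1cc([C@H]2Oc3c(OC)cc(C(=O)[C@H](C)O)cc3[C@@H]2C)cc(O[Si](C(C)C)(C(C)C)C(C)C)c1OC | intermediate
9 | (1R,2S)-1-[(2S,3S)-2-(3,4-dimethoxy-5-(triisopropylsilyloxy)phenyl)-7-methoxy-3-methyl-2,3-dihydro-1-benzofuran-5-yl]propane-1,2-diol | COc1cc([C@H]2Oc3c(OC)cc([C@@H](O)[C@H](C)O)cc3[C@@H]2C)cc(O[Si](C(C)C)(C(C)C)C(C)C)c1OC | intermediate
10 | (1R,2S)-1-[(2S,3S)-2-(3-hydroxy-4,5-dimethoxyphenyl)-7-methoxy-3-methyl-2,3-dihydro-1-benzofuran-5-yl]propane-1,2-diol | COc1cc([C@H]2Oc3c(OC)cc([C@@H](O)[C@H](C)O)cc3[C@@H]2C)cc(O)c1OC | target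

**Step count and risks**

Total step count: 7. Longest linear sequence: 5 steps (steps 3, 4, 5, 6, 7, or equally steps 1, 2, 5, 6, 7).

Steps most likely to fail:

1. Step 5. The ligand-bound aryl–palladium complex may discriminate the two alkene faces poorly in the migratory insertion, or the benzyl–palladium intermediate may be diverted into β-hydride elimination before the C–O bond forms. The fallback sets out from 6 and 3 and returns at 7. The two are joined without chiral ligand under the established oxyarylation conditions (Pd(OAc)2, Ag2CO3, 1,4-dioxane, 50 °C), which should give the trans product as a racemate, that is 7 together with the (2R,3R)-enantiomer of the dione F1. Compound 7 is then separated from it by preparative chromatography on a chiral stationary phase (supercritical CO2/alcohol) and carried into step 6.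

2. Step 6. The second, slower reduction of the electron-rich aryl ketone may stall, or the epimerisation and reduction rates may be mismatched so that anti selectivity is lost. The fallback sets out from 7 and returns at 9. The transfer hydrogenation is run at about 10 °C and stopped at the stage of hydroxy ketone 8, which is isolated. Reduction with Zn(BH4)2 in Et2O at −20 °C should then deliver hydride to the five-membered zinc chelate of the carbonyl oxygen and the α-hydroxyl from the face opposite the methyl group, giving the anti-diol 9 under substrate control. No compound outside the list arises (F0).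

3. Step 4. The iodophenol may be degraded oxidatively or the dione over-oxidised by SeO2 at high temperature, or conversion may stay incomplete. The fallback sets out from 5 and returns at 6. α-Nitrosation with isoamyl nitrite and HCl in Et2O should give 1-(4-hydroxy-3-iodo-5-methoxyphenyl)-2-(hydroxyimino)propan-1-one F2, and transoximation with aqueous formaldehyde/HCl at rt should release dione 6.

Further compounds
F1 | step 5 | 1-[(2R,3R)-2-(3,4-dimethoxy-5-(triisopropylsilyloxy)phenyl)-7-methoxy-3-methyl-2,3-dihydro-1-benzofuran-5-yl]propane-1,2-dione | COc1cc([C@@H]2Oc3c(OC)cc(C(=O)C(C)=O)cc3[C@H]2C)cc(O[Si](C(C)C)(C(C)C)C(C)C)c1OC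
F0 | step 6 | none | none
F2 | step 4 | 1-(4-hydroxy-3-iodo-5-methoxyphenyl)-2-(hydroxyimino)propan-1-one | CC(=NO)C(=O)c1cc(I)c(O)c(OC)c1
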